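Each vessel here is closed and stirred: L comes from the gas X, Z trades J for L and becomes D, and D can trade again and become Q.

| setting | elm | Tuesday's | Saturday's |
|---|---|---|---|
| Z | 2.2 M | 0.50 M | 2.0 M |
| X | 130 mM (held) | 130 mM (held) | 130 mM (held) |
| temperature | 80 °C |  |  |
| remark | run made earlier | at 80 °C throughout | at 80 °C until 3.0 min, from then on at 140 °C |
| time |  | 15 min | 15 min |

- elm (time / min: D / %): 1.33: 9; 2.50: 15; 4.00: 21; 5.00: 19; 6.00: 24; 8.00: 32; 10.0: 37

(standard deviation of a reading: 2 percentage points)

- the flask that ends with the higher amount of D, in percent of the Z charged, or "neither" when 2 percentage points or less lies between them (Tuesday's / Saturday's / neither)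
- final D, as a percentage of the Z charged, in Tuesday's
- final D, as a percentage of the Z charged, in Saturday's

- at the start none of L is dissolved
- steps thought possible: Z + L <-> J + D; D + L <-> J + Q; X <-> L; J -> E; L <-> G
- the earlier runs do not show what temperature does; that part of a forecast is a guess

I follow one molecule. While L stays near one level, which I assume for these flasks, a Z molecule has a fixed chance per minute of exchanging, so the step is pseudo-first-order. From the reading at 2.50 min, when I take little D to have gone on, I get this exchange constant κ, the chance per minute that a Z exchanges: 0.0650 min⁻¹. It is a reading, with the scatter in it, and I take it to hold for the charges of Z in Tuesday's and Saturday's.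

With x = κt, two versions solve in the head. If D never goes on, D is 1 − exp(−x). If D goes on as fast as Z exchanges, two equal time constants in series, D is x·exp(−x), which peaks where x reaches one. At 10.0 min of the elm run, x is 0.650, so the versions give 47.8% and 33.9%, and the reading is 37%. That elm reading therefore lies 22.1% of the way up from the second version.

For Tuesday's, x is 0.975, the versions give 62.3% and 36.8%, and the same position gives 42.4%. For Saturday's, I guess that heat speeds the exchanges by a factor 10, so x is 8.00, far past the peak. The versions then give >99.9% and 0.269%, and the same position, carried to a temperature the elm run does not show, gives 22.3%, so I expect Saturday's to end below Tuesday's, with the heat a guess.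

The forecast, which differs from my numbers, says Tuesday's with 54% and 45%, the latter “very uncertain”.

The simulation gives Tuesday's, with 42.6% in Tuesday's and 2.10% in Saturday's.

    Z + L ⇌ J + D (K = 93.0, k = 0.580 M⁻¹ min⁻¹, Ea = 52.0 kJ mol⁻¹, ΔH = −12.0 kJ mol⁻¹)
    D + L ⇌ J + Q (K = 6.30, k = 0.470 M⁻¹ min⁻¹, Ea = 87.0 kJ mol⁻¹, ΔH = −10.0 kJ mol⁻¹)
    X ⇌ L, rate k3*(csat - [L]) (kL = 6.10 min⁻¹)
    J → E (k = 0.00760 min⁻¹, Ea = 123 kJ mol⁻¹)
    L ⇌ G (K = 21.0, k = 0.350 min⁻¹, Ea = 110 kJ mol⁻¹, ΔH = −83.0 kJ mol⁻¹)
    (constants at 80 °C)

Tuesday's 42.6% stands beside my 42.4%, and Saturday's 2.10% beside my 22.3%. In my reckoning a neighbour flask, Tuesday's with 0.85 M of Z, keeps κ at 0.0650 min⁻¹ and the same time, so its x is again 0.975 and the same position again gives 42.4%. That flask ends with 43.5% of D and 38% of its Z still unexchanged.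

(The data are calculated for an exercise; noise was put on by code.)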